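Readings and results are simulated for an exercise, and the scatter is random.

If the green flask is to be repeated up to the asked time, the reading to watch is the slope of total product against time, and the bench rule of thumb says this slope follows the free catalyst.

- left-handed product and right-handed product together, in percent of the left-handed substrate and right-handed substrate charged together, at 8.0 min
- excess of left-handed product over right-handed product in the product at 8.0 min
- whether the exchange between left-handed substrate and right-handed substrate keeps pace with the reaction: how far the product's excess at 8.0 min gets from its value without exchange to its value with instant exchange (above 80% keeps pace, below 20% hardly takes part, else lags behind)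

common to all: left-handed substrate 0.050 M; right-handed substrate 0.050 M; gas 3.5 mM (held); racemization catalyst 0.75 mM; impurity 0.24 mM

|  | free catalyst | remark | time |
|---|---|---|---|
| green | 7 mM | the very flask that is asked about, followed so far |  |
| teal | 14 mM | run made earlier |  |
| flask | 7.0 mM |  | 8.0 min |

| run | time / min | left-handed product / % | right-handed product / % |
|---|---|---|---|
| green | 0.250 | 0.3 | 0.4 |
| green | 0.833 | 2.4 | 0.8 |
| green | 1.33 | 4.6 | 2.0 |
| green | 2.50 | 6.8 | 3.1 |
| green | 3.00 | 8.3 | 4.0 |
| teal | 0.667 | 1.9 | 0.2 |
| teal | 1.33 | 4.3 | 2.3 |
| teal | 2.00 | 6.0 | 1.8 |
| teal | 2.50 | 8.1 | 3.6 |
| teal | 3.00 | 9.5 | 3.0 |

(standard deviation of a reading: 0.5 percentage points)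

- free catalyst is single-handed; left-handed substrate and right-handed substrate are mirror images of each other, charged as a racemate, each of them at the stated concentration
- at the start none of reagent is dissolved
- the numbers in the tables scatter by 0.5 percentage points (one standard deviation)
- steps thought possible: reagent + free catalyst + left-handed substrate -> free catalyst + left-handed product; reagent + free catalyst + right-handed substrate -> free catalyst + right-handed product; left-handed substrate + racemization catalyst <-> right-handed substrate + racemization catalyst; gas <-> reagent; racemization catalyst + impurity -> spent catalyst A; reagent + free catalyst -> spent catalyst B
- an excess is the difference of the two amounts in percent of their sum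
- an excess is below zero if the other one leads

The teal run holds 2.00 times the free catalyst of the green run, yet at 3.00 min its total product is 1.02 times the green total, so within the scatter the rule of thumb fails in these runs. The steps on offer suggest a reading: reagent starts undissolved and enters from the gas, and if the free catalyst uses it as it arrives, its concentration stays low and product grows at the pace of the transfer.

The two totals at 3.00 min give a reading of 0.0413 min⁻¹, with the scatter of the readings in it: this is the supply pace, the share of the charged substrates turned into product per minute. My own straight line for the green flask then reaches 33.0% at 8.0 min. That line meets the whole charge at 24.2 min, which is its border, and the asked time lies at a third of the way there.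

The forecast says 31%, 39% and lags behind, its yield standing below my line. On the exchange it says: “With the racemization catalyst partly poisoned, I guess it lags”.

The green flask gives 34.2% and 38.0%, and the exchange hardly takes part: it covers 8.4% of the way to the excess with instant exchange, so the forecast's yield and excess hold and its verdict on pace does not.

    reagent + free catalyst + left-handed substrate → free catalyst + left-handed product (k = 2000 M⁻² s⁻¹)
    reagent + free catalyst + right-handed substrate → free catalyst + right-handed product (k = 760 M⁻² s⁻¹)
    left-handed substrate + racemization catalyst ⇌ right-handed substrate + racemization catalyst, rate k3*[racemization catalyst]*[left-handed substrate] forward; the back reaction follows from the equilibrium constant (k = 0.530 M⁻¹ s⁻¹)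
    gas ⇌ reagent, rate k4*(csat - [reagent]) (kL = 0.0210 s⁻¹)
    racemization catalyst + impurity → spent catalyst A (k = 2400 M⁻¹ s⁻¹)
    reagent + free catalyst → spent catalyst B (k = 0.160 M⁻¹ s⁻¹)

The yield stands where it does through the transfer of gas to reagent, the rate-limiting step, together with the reading being taken at 8.0 min: without that drag the same flask reacts >99.9% by then. Reagent is 1.21 × 10⁻⁴ M at 8.00 min, far below the saturation of 3.5 mM, and the flask's mean pace of 0.0428 min⁻¹ lies near the supply pace 0.0413 min⁻¹.

With 0.018 M of free catalyst in the neighbour flask, the supply pace gives 33.0% at 8.0 min. The computed flask gives 34.8%.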